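**Strategy.** Ring C (the dihydropyranone) is cut at two bonds, C2–C3 and O1–C8a, which divides the target into a chromene aldehyde (ring B part) and a 2-fluoroaryl methyl ketone (ring A). The key step is a one-flask formal hetero-[4+2] annulation: a catalytic enantioselective Mukaiyama aldol forms C2–C3 and sets C2, then fluoride-relayed desilylation lets the C2 oxygen displace the fluoride at C8a (SNAr). It exploits the C4 carbonyl, which makes C3 nucleophilic and, being ortho to C8a, activates that ring A carbon for substitution. The precursors are a trimethylsilyl enol ether bearing an ortho C–F bond and an achiral aldehyde.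

Key step: step 8

Flavanone numbering is used throughout (O1, C2, C3, C4, C4a, C5–C8, C8a). Ring A is the benzo ring of the chromanone, ring C its pyranone ring, and ring B the aryl group at C2 with its fused dimethylpyran. The target is the (2S) enantiomer.

Assumption: the facial sense of the tryptophan-derived oxazaborolidinone is taken by analogy with simple aromatic aldehydes, so the (R)-tryptophan catalyst is written for Si-face attack; if a model aldol showed the opposite sense, the (S)-tryptophan catalyst would be used with nothing else changed.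

Step 1
Reactants: 1 4-bromo-3-fluorophenol
Product: 2 1-bromo-2-fluoro-4-(methoxymethoxy)benzene
Conditions: MOMCl, i-Pr2NEt, CH2Cl2, 0 °C → rt
Reagents that add atoms: chloromethyl methyl ether (MOMCl), COCCl
Why: Williamson-type O-alkylation of the phenol gives the MOM ether, which protects the future C7 hydroxyl and serves as a directing group for the next step.

Step 2
Reactants: 2 1-bromo-2-fluoro-4-(methoxymethoxy)benzene; 3 1-bromo-3-methylbut-2-ene (prenyl bromide)
Product: 5 1-bromo-2-fluoro-4-(methoxymethoxy)-3-(3-methylbut-2-en-1-yl)benzene, via aryllithium 4 (not isolated)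
Conditions: LDA, THF, −78 °C; CuBr·SMe2 (10 mol%), then 3, −78 → −30 °C
Reagents that add atoms: none
Why: Directed ortho-metalation, in which LDA removes the most acidic ring hydrogen (flanked by fluorine and the MOM ether) without touching the C–Br bond, followed by copper-catalysed SN2-type allylic substitution at the primary carbon of 3, kept cold to hold back loss of lithium fluoride.

Step 3
Reactants: 5 1-bromo-2-fluoro-4-(methoxymethoxy)-3-(3-methylbut-2-en-1-yl)benzene; 6 N-methoxy-N-methylacetamide
Product: 9 1-[2-fluoro-4-(methoxymethoxy)-3-(3-methylbut-2-en-1-yl)phenyl]ethan-1-one, via arylmagnesium chloride 7 (not isolated), via magnesium hemiaminal adduct 8 (not isolated)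
Conditions: i-PrMgCl·LiCl, THF, −15 → 0 °C; then 6, 0 °C → rt; aq. NH4Cl
Reagents that add atoms: none
Why: Bromine–magnesium exchange (accelerated by the ortho fluorine, and giving an arylmagnesium much less prone to fluoride loss than the aryllithium) followed by Weinreb ketone synthesis, in which the chelated tetrahedral adduct 8 should prevent over-addition.

Step 4
Reactants: 9 1-[2-fluoro-4-(methoxymethoxy)-3-(3-methylbut-2-en-1-yl)phenyl]ethan-1-one
Product: 11 {1-[2-fluoro-4-(methoxymethoxy)-3-(3-methylbut-2-en-1-yl)phenyl]ethenyl}oxy(trimethyl)silane, via lithium enolate 10 (not isolated)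
Conditions: LDA, THF, −78 °C; TMSCl, −78 °C → rt; non-aqueous work-up (pentane, filtration)
Reagents that add atoms: chlorotrimethylsilane (TMSCl), C[Si](C)(C)Cl
Why: Kinetic enolisation of the methyl ketone and O-silylation (silyl enol ether formation) under basic conditions that should spare the MOM ether, the prenyl group and the C–F bond.

Step 5
Reactants: 12 4-hydroxybenzaldehyde; 3 1-bromo-3-methylbut-2-ene (prenyl bromide)
Product: 13 4-hydroxy-3-(3-methylbut-2-en-1-yl)benzaldehyde
Conditions: KOH, H2O, 0 °C → rt
Reagents that add atoms: none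
Why: Direct ortho C-alkylation of the ambident phenoxide in water, where hydrogen bonding to the oxygen favours attack through carbon; a known but modest-yielding C-prenylation.

Step 6
Reactants: 13 4-hydroxy-3-(3-methylbut-2-en-1-yl)benzaldehyde; 14 3-chloro-3-methylbut-1-yne
Product: 15 4-[(2-methylbut-3-yn-2-yl)oxy]-3-(3-methylbut-2-en-1-yl)benzaldehyde
Conditions: K2CO3, KI (cat.), CuI (cat.), acetone, reflux
Reagents that add atoms: none
Why: Copper-assisted O-propargylation of the phenol with the tertiary propargylic chloride (Williamson-type etherification) gives the aryl 1,1-dimethylpropargyl ether needed for chromene formation.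

Step 7
Reactants: 15 4-[(2-methylbut-3-yn-2-yl)oxy]-3-(3-methylbut-2-en-1-yl)benzaldehyde
Product: 18 2,2-dimethyl-8-(3-methylbut-2-en-1-yl)-2H-chromene-6-carbaldehyde, via allenylphenol 16 (not isolated), via o-quinone methide 17 (not isolated)
Conditions: PhNEt2, 190 °C
Reagents that add atoms: none
Why: Thermal aryl propargyl ether Claisen rearrangement to allenylphenol 16, [1,5]-hydrogen shift to o-quinone methide 17 and oxa-6π electrocyclisation; only one ortho position is free, so the dimethylpyran ring can only close there.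

Step 8
Reactants: 11 {1-[2-fluoro-4-(methoxymethoxy)-3-(3-methylbut-2-en-1-yl)phenyl]ethenyl}oxy(trimethyl)silane; 18 2,2-dimethyl-8-(3-methylbut-2-en-1-yl)-2H-chromene-6-carbaldehyde
Product: 21 (2S)-2-[2,2-dimethyl-8-(3-methylbut-2-en-1-yl)-2H-chromen-6-yl]-7-(methoxymethoxy)-8-(3-methylbut-2-en-1-yl)-2,3-dihydro-4H-chromen-4-one, via silyl aldolate 19 (not isolated), via cesium alkoxide 20 (not isolated)
Conditions: 11 (1.0 equiv), 18 (1.2 equiv), B-butyl oxazaborolidinone from N-tosyl-(R)-tryptophan and n-BuB(OH)2 (20 mol%), EtCN, −78 °C; then CsF (0.5 equiv), DMF, −40 °C → rt; AcOH quench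
Reagents that add atoms: none
Why: The boron Lewis acid binds the formyl oxygen of 18 and enol silane 11 adds through an open transition state with silyl transfer to give β-silyloxy ketone 19 (new C2–C3 bond); fluoride then cleaves the O–Si bond and alkoxide 20 adds to the fluorine-bearing carbon ortho to the ketone, the Meisenheimer adduct expelling fluoride, which returns to desilylate the next molecule (new O1–C8a bond). The closest known reaction types are the oxazaborolidinone-catalysed asymmetric Mukaiyama aldol of aryl methyl ketone enol silanes with aromatic aldehydes and the fluoride-mediated SNAr etherification of silyl ethers with carbonyl-activated aryl fluorides, joined here as a tandem aldol–SNAr annulation (a formal hetero-[4+2] of the C=O of 18 with the C3–C4–C4a–C8a unit of 11). Ring C is closed by 6-exo-trig attack of the C2 oxygen on C8a in an addition–elimination (SNAr) mode. The C2 stereocentre is set in the aldol by the catalyst, whose indole should shield one face of the bound aldehyde so that the Si face is attacked, and it is carried unchanged through the closure because the C2–O bond is never broken. The step needs enantiofacial control and a ring closure that outruns retro-aldol cleavage and β-elimination to the chalcone; the fluoride leaving group ortho to the ketone, the intramolecular six-membered closure, the masked phenol (MOM ether) and the low, fluoride-relayed concentration of alkoxide should secure this.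

Step 9
Reactants: 21 (2S)-2-[2,2-dimethyl-8-(3-methylbut-2-en-1-yl)-2H-chromen-6-yl]-7-(methoxymethoxy)-8-(3-methylbut-2-en-1-yl)-2,3-dihydro-4H-chromen-4-one
Product: 22 (2S)-2-[2,2-dimethyl-8-(3-methylbut-2-en-1-yl)-2H-chromen-6-yl]-7-hydroxy-8-(3-methylbut-2-en-1-yl)-2,3-dihydro-4H-chromen-4-one
Conditions: HCl (3 M aq.), MeOH, 40 °C
Reagents that add atoms: none
Why: Acid-catalysed acetal exchange (methanolysis of the MOM ether) frees the C7 phenol; dilute acid at mild temperature should leave the prenyl groups, the chromene and the C2 stereocentre untouched, since flavanone ring opening is base-promoted.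

**Compound list**

1 | 4-bromo-3-fluorophenol | Oc1ccc(Br)c(F)c1 | starting material
2 | 1-bromo-2-fluoro-4-(methoxymethoxy)benzene | COCOc1ccc(Br)c(F)c1 | intermediate
3 | 1-bromo-3-methylbut-2-ene (prenyl bromide) | CC(C)=CCBr | starting material
4 | [3-bromo-2-fluoro-6-(methoxymethoxy)phenyl]lithium | COCOc1ccc(Br)c(F)c1[Li] | intermediate (not isolated)
5 | 1-bromo-2-fluoro-4-(methoxymethoxy)-3-(3-methylbut-2-en-1-yl)benzene | COCOc1ccc(Br)c(F)c1CC=C(C)C | intermediate
6 | N-methoxy-N-methylacetamide | CC(=O)N(C)OC | starting material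
7 | [2-fluoro-4-(methoxymethoxy)-3-(3-methylbut-2-en-1-yl)phenyl]magnesium chloride | COCOc1ccc([Mg]Cl)c(F)c1CC=C(C)C | intermediate (not isolated)
8 | chloromagnesium 1-[2-fluoro-4-(methoxymethoxy)-3-(3-methylbut-2-en-1-yl)phenyl]-1-[methoxy(methyl)amino]ethan-1-olate | CC(O[Mg]Cl)(N(C)OC)c1ccc(OCOC)c(CC=C(C)C)c1F | intermediate (not isolated)
9 | 1-[2-fluoro-4-(methoxymethoxy)-3-(3-methylbut-2-en-1-yl)phenyl]ethan-1-one | CC(=O)c1ccc(OCOC)c(CC=C(C)C)c1F | intermediate
10 | lithium 1-[2-fluoro-4-(methoxymethoxy)-3-(3-methylbut-2-en-1-yl)phenyl]ethen-1-olate | [Li]OC(=C)c1ccc(OCOC)c(CC=C(C)C)c1F | intermediate (not isolated)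
11 | {1-[2-fluoro-4-(methoxymethoxy)-3-(3-methylbut-2-en-1-yl)phenyl]ethenyl}oxy(trimethyl)silane | C=C(O[Si](C)(C)C)c1ccc(OCOC)c(CC=C(C)C)c1F | intermediate
12 | 4-hydroxybenzaldehyde | O=Cc1ccc(O)cc1 | starting material
13 | 4-hydroxy-3-(3-methylbut-2-en-1-yl)benzaldehyde | CC(C)=CCc1cc(C=O)ccc1O | intermediate
14 | 3-chloro-3-methylbut-1-yne | CC(C)(Cl)C#C | starting material
15 | 4-[(2-methylbut-3-yn-2-yl)oxy]-3-(3-methylbut-2-en-1-yl)benzaldehyde | CC(C)=CCc1cc(C=O)ccc1OC(C)(C)C#C | intermediate
16 | 4-hydroxy-3-(3-methylbuta-1,2-dien-1-yl)-5-(3-methylbut-2-en-1-yl)benzaldehyde | CC(C)=CCc1cc(C=O)cc(C=C=C(C)C)c1O | intermediate (not isolated)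
17 | 5-(3-methylbut-2-en-1-yl)-3-(3-methylbut-2-en-1-ylidene)-4-oxocyclohexa-1,5-diene-1-carbaldehyde | O=C1C(CC=C(C)C)=CC(C=O)=CC1=CC=C(C)C | intermediate (not isolated)
18 | 2,2-dimethyl-8-(3-methylbut-2-en-1-yl)-2H-chromene-6-carbaldehyde | CC(C)=CCc1cc(C=O)cc2c1OC(C)(C)C=C2 | intermediate
19 | (3S)-3-[2,2-dimethyl-8-(3-methylbut-2-en-1-yl)-2H-chromen-6-yl]-1-[2-fluoro-4-(methoxymethoxy)-3-(3-methylbut-2-en-1-yl)phenyl]-3-[(trimethylsilyl)oxy]propan-1-one | CC(C)=CCc1cc([C@@H](O[Si](C)(C)C)CC(=O)c3ccc(OCOC)c(CC=C(C)C)c3F)cc2c1OC(C)(C)C=C2 | intermediate (not isolated)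
20 | cesium (1S)-1-[2,2-dimethyl-8-(3-methylbut-2-en-1-yl)-2H-chromen-6-yl]-3-[2-fluoro-4-(methoxymethoxy)-3-(3-methylbut-2-en-1-yl)phenyl]-3-oxopropan-1-olate | CC(C)=CCc1cc([C@@H]([O-])CC(=O)c3ccc(OCOC)c(CC=C(C)C)c3F)cc2c1OC(C)(C)C=C2.[Cs+] | intermediate (not isolated)
21 | (2S)-2-[2,2-dimethyl-8-(3-methylbut-2-en-1-yl)-2H-chromen-6-yl]-7-(methoxymethoxy)-8-(3-methylbut-2-en-1-yl)-2,3-dihydro-4H-chromen-4-one | CC(C)=CCc1cc([C@@H]2CC(=O)c3ccc(OCOC)c(CC=C(C)C)c3O2)cc2c1OC(C)(C)C=C2 | intermediate
22 | (2S)-2-[2,2-dimethyl-8-(3-methylbut-2-en-1-yl)-2H-chromen-6-yl]-7-hydroxy-8-(3-methylbut-2-en-1-yl)-2,3-dihydro-4H-chromen-4-one | CC(C)=CCc1cc([C@@H]2CC(=O)c3ccc(O)c(CC=C(C)C)c3O2)cc2c1OC(C)(C)C=C2 | target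

Total step count: 9. Longest linear sequence: 6 steps (steps 1, 2, 3, 4, 8 and 9).

**Steps most likely to fail**

Step 8 is the riskiest. The enantiomeric purity could be eroded by retro-aldol cleavage and re-addition at the stage of alkoxide 20 before the ring closes, or by fluoride-induced opening of 21 to the chalcone and re-closure; β-elimination of the aldolate could also divert material. The fallback gives up catalyst control and resolves instead. It sets out from ketone 9 and aldehyde 18. Ketone 9 is deprotonated (LDA, THF, −78 °C) to enolate 10, and 18 is added to give the racemic aldolate lithium 1-[2,2-dimethyl-8-(3-methylbut-2-en-1-yl)-2H-chromen-6-yl]-3-[2-fluoro-4-(methoxymethoxy)-3-(3-methylbut-2-en-1-yl)phenyl]-3-oxopropan-1-olate F1. On addition of DMF and warming to room temperature, F1 should cyclise in the same flask by SNAr to racemic 2-[2,2-dimethyl-8-(3-methylbut-2-en-1-yl)-2H-chromen-6-yl]-7-(methoxymethoxy)-8-(3-methylbut-2-en-1-yl)-2,3-dihydro-4H-chromen-4-one F2. Retro-aldol equilibration is harmless here, because the irreversible ring closure drains the aldolate. Preparative supercritical-fluid chromatography on amylose tris(3,5-dimethylphenylcarbamate) would then separate 21 from its antipode, (2R)-2-[2,2-dimethyl-8-(3-methylbut-2-en-1-yl)-2H-chromen-6-yl]-7-(methoxymethoxy)-8-(3-methylbut-2-en-1-yl)-2,3-dihydro-4H-chromen-4-one F3, and the route is rejoined at 21.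

Step 2 comes second. Aryllithium 4 could lose lithium fluoride (aryne formation) before it is allylated, or the allylic substitution could occur at the tertiary terminus of 3. The fallback forms the aryl–prenyl bond by cross-coupling and sets out from 2. Compound 2 is lithiated as before and quenched at −78 °C with I2, a trap fast enough to outrun fluoride loss, to give 1-bromo-2-fluoro-3-iodo-4-(methoxymethoxy)benzene F4. A chemoselective Stille coupling at the C–I bond with tributyl(3-methylbut-2-en-1-yl)stannane (Pd(PPh3)4, CuI, CsF, DMF, 45 °C) should then give 5, where the route is rejoined.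

Step 5 comes third. O-alkylation of the phenoxide and double alkylation could outcompete mono-C-alkylation. The fallback delivers the prenyl group by aromatic Claisen rearrangement and sets out from 12 and 14. Phenol 12 is O-alkylated with 14 (K2CO3, KI, CuI cat., acetone, reflux) to 4-[(2-methylbut-3-yn-2-yl)oxy]benzaldehyde F5. Semi-hydrogenation (H2, Pd/CaCO3 poisoned with Pb(OAc)2, quinoline, EtOAc) gives 4-[(2-methylbut-3-en-2-yl)oxy]benzaldehyde F6. Heating F6 (PhNEt2, 150 °C) should give 13 by [3,3]-sigmatropic shift and tautomerisation, and the route is rejoined at 13.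

**Further compounds**

F1 | step 8 | lithium 1-[2,2-dimethyl-8-(3-methylbut-2-en-1-yl)-2H-chromen-6-yl]-3-[2-fluoro-4-(methoxymethoxy)-3-(3-methylbut-2-en-1-yl)phenyl]-3-oxopropan-1-olate (racemic) | CC(C)=CCc1cc(C([O-])CC(=O)c3ccc(OCOC)c(CC=C(C)C)c3F)cc2c1OC(C)(C)C=C2.[Li+]
F2 | step 8 | 2-[2,2-dimethyl-8-(3-methylbut-2-en-1-yl)-2H-chromen-6-yl]-7-(methoxymethoxy)-8-(3-methylbut-2-en-1-yl)-2,3-dihydro-4H-chromen-4-one (racemic) | CC(C)=CCc1cc(C2CC(=O)c3ccc(OCOC)c(CC=C(C)C)c3O2)cc2c1OC(C)(C)C=C2
F3 | step 8 | (2R)-2-[2,2-dimethyl-8-(3-methylbut-2-en-1-yl)-2H-chromen-6-yl]-7-(methoxymethoxy)-8-(3-methylbut-2-en-1-yl)-2,3-dihydro-4H-chromen-4-one | CC(C)=CCc1cc([C@H]2CC(=O)c3ccc(OCOC)c(CC=C(C)C)c3O2)cc2c1OC(C)(C)C=C2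
F4 | step 2 | 1-bromo-2-fluoro-3-iodo-4-(methoxymethoxy)benzene | COCOc1ccc(Br)c(F)c1I
F5 | step 5 | 4-[(2-methylbut-3-yn-2-yl)oxy]benzaldehyde | O=Cc1ccc(OC(C)(C)C#C)cc1
F6 | step 5 | 4-[(2-methylbut-3-en-2-yl)oxy]benzaldehyde | O=Cc1ccc(OC(C)(C)C=C)cc1
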